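The numbers in the tables were generated by integration on assumed constants, noise included.

The spring run ended at 80.0 s with 77.5% target and 0% substrate, so 22.5% of the charge had gone elsewhere, and the meeting opened on that gap.

| setting | spring | summer | Thursday's | Friday's | Tuesday's | Monday's |
|---|---|---|---|---|---|---|
| substrate | 0.0020 M | 0.0020 M | 0.0020 M | 0.0020 M | 0.0020 M | 0.0020 M (fed, over 1.60 min) |
| reagent | 2 mM | 2 mM | 2.00 mM (fed, over 1.60 min) | 2.00 mM | 2.00 mM | 2.00 mM |
| free catalyst | 2 µM | 4 µM | 2.0 µM | 2.0 µM | 2.0 µM | 2.0 µM |
| remark | run made earlier | run made earlier | a stirred flask in which reagent is dosed at a steady rate over 1.60 min without added volume, worked up at 2.0 min | everything together in a closed stirred flask, run for 2.0 min | one stirred flow tank at steady state, fed with the mixture as stated, mean residence time 2.0 min | a stirred flask in which substrate is dosed at a steady rate over 1.60 min without added volume, worked up at 2.0 min |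
| time |  |  | 2.0 min | 2.0 min |  | 2.0 min |

| run | time / s | target / % | substrate / % |
|---|---|---|---|
| spring | 10.0 | 25.0 | 71.2 |
| spring | 20.0 | 43.8 | 47.8 |
| spring | 30.0 | 56.8 | 29.6 |
| spring | 50.0 | 70.6 | 8.1 |
| spring | 80.0 | 77.5 | 0 |
| summer | 10.0 | 44.8 | 49.0 |
| summer | 15.0 | 59.0 | 31.9 |
| summer | 20.0 | 70.3 | 19.3 |
| summer | 25.0 | 77.8 | 10.1 |

(readings scatter by 0.5 percentage points)

- the stated concentrations are those of everything mixed, before any reaction; amounts are the same in each set-up
- the feed brings no volume worth counting
- the earlier runs were made in a closed, stirred flask

1. the set-up with the highest amount of target at the outlet or at the end, in percent of the substrate put in ("none" if the first two lie within 2 percentage points) (Thursday's / Friday's / Tuesday's / Monday's / none)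
2. amount of target at the outlet or at the end, in percent of the substrate put in, Thursday's
3. amount of target at the outlet or at the end, in percent of the substrate put in, Friday's
4. amount of target at the outlet or at the end, in percent of the substrate put in, Tuesday's
5. amount of target at the outlet or at the end, in percent of the substrate put in, Monday's

The first speaker proposed to follow one substrate molecule to its fork: it enters the catalyst's round and leaves as target, or it meets a target and both are lost. She counted two units of gap per meeting. Between 10.0 s and 50.0 s the spring gap grew by 18 percentage points, and she held that against [substrate] times [target] summed over those readings. This gave 7.20 M⁻¹ s⁻¹, the loss constant, a second-order rate constant read from the readings.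

The second speaker took the other branch. She took one reagent to go per substrate entering, counted target plus half the gap as entered, and read the reagent left in the spring run as a pseudo-first-order decay with the constant 0.0340 s⁻¹ at that catalyst.

The chair put both to Tuesday's tank. Entry balanced against outflow lets 80.3% of the substrate enter. Meetings then follow from the loss constant, the residence time and the outlet amounts, each short by those meetings, and they come to 10.7%. That leaves 69.6% target.

Friday's repeats the spring recipe, so the chair took the last spring reading, 77.5%. The second speaker added a warning on Monday's: with the reagent still at its full charge, entry at 0.0340 s⁻¹ is faster than the feed at 0.0104 s⁻¹, but once the reagent left falls to about 30.6% she expected substrate to stand beside much target.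

The forecast named Monday's, with 68%, 77.5%, 67% and 89% in the order Thursday's, Friday's, Tuesday's, Monday's, saying of Monday's that “side loss is small”, and its Tuesday's figure lies below the chair's.

Monday's gave 83.0%, the highest, against 77.4% for Friday's, 67.2% for Thursday's and 67.0% for Tuesday's.

    reagent + catalyst intermediate A ⇌ catalyst intermediate B (K = 400 M⁻¹, k = 3.50 × 10⁵ M⁻¹ s⁻¹)
    substrate + target → side product (k = 7.30 M⁻¹ s⁻¹)
    substrate + free catalyst → catalyst intermediate A (k = 70000 M⁻¹ s⁻¹)
    2 catalyst intermediate C → spent catalyst (k = 15000 M⁻¹ s⁻¹)
    catalyst intermediate C → free catalyst + target (k = 820 s⁻¹)
    catalyst intermediate B ⇌ released group + catalyst intermediate C (K = 0.0330 M, k = 95.0 s⁻¹)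

Monday's highest concentration of substrate was 2.75 × 10⁻⁴ M. At the end of its feed Monday's flask held 13.7% substrate beside 74.6% target, and at 2.00 min it held 1.89% beside 83.0%. Averaging those two products, the loss constant gives 4.1 points of new gap over Monday's last stretch. Monday's side product went from 11.5% to 15.1%.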